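**Numbering (halimane):** ring A = C1–C5, C10; ring B = C5–C10; side chain C11–C15 (C16 = CH3 on C13); C17 on C8, C20 on C9, C18 (CO2H) and C19 (CH3) on C4.

**Plan**
- Cuts: ring A across C4–C5 and C2–C3 (retro-Diels–Alder to methacrolein and a ring-B 2-vinylcyclohexene); the side chain at C12–C13 (B-alkyl Suzuki) and at the C13–O/C14–O bonds; C8–C17 and C9–C11 (conjugate addition/aldol on 2-methylcyclohexenone).
- Forward: ring B with C8/C9 first, chain attached, C10 ketone → enol triflate → diene, then ring A in one cycloaddition; side-chain oxygenation follows and the C18 aldehyde is oxidised last.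
- Stereochemistry: C8 by Cu-catalysed conjugate addition; C9 relayed from C8 (electrophile enters anti to the C8 methyl); C4 and C5 together in the Diels–Alder step (catalyst-fixed dienophile face, exo topology); C13/C14 by asymmetric epoxidation and invertive opening at C13.
- Enabling feature: ring A is a cyclohexene whose only double bond, C1=C10, lies between C1 and the ring-fusion carbon, next to the H-bearing C5 and the quaternary C4 that carries the C18 carbonyl and C19. This is the retron of methacrolein (C3, C4, C18, C19) adding to the diene C5=C10–C1=C2, which the C10 ketone delivers regiospecifically because C9 is quaternary.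

Key step: step 8

Remark: aldol 3 is carried as both carbinol epimers (they converge in step 2); ligand and catalyst antipodes are specified by the face they must deliver to.

**Step 1**
Reactants: 1 2-methylcyclohex-2-en-1-one
Product: 3 (2R,3R)-2-(1-hydroxyethyl)-2,3-dimethylcyclohexan-1-one (both carbinol epimers), via dimethylaluminium enolate 2 (not isolated)
Conditions: Me3Al, CuTC (2 mol %), chiral phosphoramidite (4 mol %; antipode delivering CH3 to the C3-Re face), Et2O, −30 °C; then MeCHO, −78 → −30 °C; aq. Rochelle salt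
Reagents that add atoms: trimethylaluminium C[Al](C)C; acetaldehyde CC=O
Why: Cu-catalysed asymmetric conjugate addition sets C8, and the regiodefined aluminium enolate should undergo aldol addition anti to the new C8 methyl, which sets the quaternary C9 with the two methyls cis (tandem conjugate addition–aldol).

**Step 2**
Reactants: 3 (2R,3R)-2-(1-hydroxyethyl)-2,3-dimethylcyclohexan-1-one
Product: 4 (2S,3R)-2-ethenyl-2,3-dimethylcyclohexan-1-one
Conditions: Burgess reagent, toluene, 70 °C
Reagents that add atoms: none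
Why: Burgess syn-elimination can only use the CH3 hydrogens because C9 is quaternary, so both carbinol epimers should converge on the vinyl group.

**Step 3**
Reactants: 5 but-2-yn-1-ol
Product: 6 tert-butyl(but-2-yn-1-yloxy)dimethylsilane
Conditions: TBSCl, imidazole, CH2Cl2, 0 °C → rt
Reagents that add atoms: tert-butyldimethylsilyl chloride CC(C)(C)[Si](C)(C)Cl
Why: Standard silylation of a primary alcohol; the free OH would not survive the hydride and base steps that follow.

**Step 4**
Reactants: 6 tert-butyl(but-2-yn-1-yloxy)dimethylsilane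
Product: 8 tert-butyl{[(2E)-3-iodobut-2-en-1-yl]oxy}dimethylsilane, via alkenylzirconocene chloride 7 (not isolated)
Conditions: Cp2Zr(H)Cl, THF, rt; then I2, 0 °C
Reagents that add atoms: iodine II
Why: Hydrozirconation adds Zr–H syn with Zr at the less hindered, methyl-bearing carbon, and iodinolysis with retention should give the (E)-iodide (hydrozirconation–iodination).

**Step 5**
Reactants: 4 (2S,3R)-2-ethenyl-2,3-dimethylcyclohexan-1-one; 8 tert-butyl{[(2E)-3-iodobut-2-en-1-yl]oxy}dimethylsilane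
Product: 10 (2S,3R)-2-[(3E)-5-{[tert-butyl(dimethyl)silyl]oxy}-3-methylpent-3-en-1-yl]-2,3-dimethylcyclohexan-1-one, via B-alkyl-9-BBN borane 9 (not isolated)
Conditions: 9-BBN, THF, 0 °C → rt; then 8, Pd(dppf)Cl2 (5 mol %), AsPh3, Cs2CO3, DMF/H2O, rt
Reagents that add atoms: none
Why: Anti-Markovnikov hydroboration of the vinyl group (9-BBN is slow towards the hindered ketone) and B-alkyl Suzuki–Miyaura coupling with retention of the iodide geometry should fix the 13E alkene.

**Step 6**
Reactants: 10 (2S,3R)-2-[(3E)-5-{[tert-butyl(dimethyl)silyl]oxy}-3-methylpent-3-en-1-yl]-2,3-dimethylcyclohexan-1-one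
Product: 12 (5R,6S)-6-[(3E)-5-{[tert-butyl(dimethyl)silyl]oxy}-3-methylpent-3-en-1-yl]-5,6-dimethylcyclohex-1-en-1-yl trifluoromethanesulfonate, via potassium enolate 11 (not isolated)
Conditions: KHMDS, THF, −78 °C; PhNTf2, −78 → 0 °C
Reagents that add atoms: N-phenylbis(trifluoromethanesulfonimide) O=S(=O)(N(c1ccccc1)S(=O)(=O)C(F)(F)F)C(F)(F)F
Why: The ketone can enolise only towards C5 (C9 is quaternary), so O-triflation should give a single enol triflate.

**Step 7**
Reactants: 12 (5R,6S)-6-[(3E)-5-{[tert-butyl(dimethyl)silyl]oxy}-3-methylpent-3-en-1-yl]-5,6-dimethylcyclohex-1-en-1-yl trifluoromethanesulfonate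
Product: 13 tert-butyl({(2E)-5-[(1S,6R)-2-ethenyl-1,6-dimethylcyclohex-2-en-1-yl]-3-methylpent-2-en-1-yl}oxy)dimethylsilane
Conditions: Bu3SnCH=CH2, Pd(PPh3)4 (5 mol %), LiCl, THF, 65 °C
Reagents that add atoms: tributyl(vinyl)stannane C=C[Sn](CCCC)(CCCC)CCCC
Why: Stille coupling of an enol triflate with a vinylstannane (LiCl-promoted) should give the semicyclic diene C5=C10–C1=C2 without touching the stereocentres.

**Step 8**
Reactants: 13 tert-butyl({(2E)-5-[(1S,6R)-2-ethenyl-1,6-dimethylcyclohex-2-en-1-yl]-3-methylpent-2-en-1-yl}oxy)dimethylsilane; 14 methacrolein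
Product: 15 (1S,5S,6R,8aS)-5-[(3E)-5-{[tert-butyl(dimethyl)silyl]oxy}-3-methylpent-3-en-1-yl]-1,5,6-trimethyl-1,2,3,5,6,7,8,8a-octahydronaphthalene-1-carbaldehyde
Conditions: 14 (5 equiv), triflimide-activated diphenylprolinol-derived o-tolyl-oxazaborolidine (20 mol %; antipode exposing the Cα-Re face of the enal), CH2Cl2, −78 → −40 °C
Reagents that add atoms: none
Why: Concerted, asynchronous [4+2] cycloaddition of the s-trans methacrolein–oxazaborolidinium complex with the semicyclic 1,2-dialkyl diene; the closest known type is the cationic oxazaborolidine-catalysed Diels–Alder reaction of 2-substituted acroleins with 1-vinylcyclohexenes. Ring A closes by suprafacial formation of C3–C2 and C4–C5 on one diene face, which places the double bond at C1=C10 by construction. C4 is set by the catalyst, which leaves only the Cα-Re face of the bound enal open; C5 follows from the exo topology (formyl exo, methyl endo), which puts CHO cis to H5 and so uses the diene face syn to the C9 methyl. The ortho regiochemistry (C4 to C5, C3 to C2) rests on the larger HOMO coefficient at the unsubstituted vinyl terminus C2. The exo mode is required; it should be favoured by the α-methyl group of the dienophile and by the quaternary C9 next to C10, which crowds an endo formyl–catalyst unit on either face. The diene itself offers little facial bias (C9 carries CH3 and a CH2 chain), so the catalyst-fixed dienophile face must decide between the two exo modes, and this is the main risk.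

**Step 9**
Reactants: 15 (1S,5S,6R,8aS)-5-[(3E)-5-{[tert-butyl(dimethyl)silyl]oxy}-3-methylpent-3-en-1-yl]-1,5,6-trimethyl-1,2,3,5,6,7,8,8a-octahydronaphthalene-1-carbaldehyde
Product: 16 (1S,5S,6R,8aS)-5-[(3E)-5-hydroxy-3-methylpent-3-en-1-yl]-1,5,6-trimethyl-1,2,3,5,6,7,8,8a-octahydronaphthalene-1-carbaldehyde
Conditions: TBAF, THF, 0 °C
Reagents that add atoms: none
Why: Fluoride cleaves the allylic silyl ether; the non-enolisable α-quaternary aldehyde and both alkenes should be inert.

**Step 10**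
Reactants: 16 (1S,5S,6R,8aS)-5-[(3E)-5-hydroxy-3-methylpent-3-en-1-yl]-1,5,6-trimethyl-1,2,3,5,6,7,8,8a-octahydronaphthalene-1-carbaldehyde
Product: 17 (1S,5S,6R,8aS)-5-{2-[(2S,3S)-3-(hydroxymethyl)-2-methyloxiran-2-yl]ethyl}-1,5,6-trimethyl-1,2,3,5,6,7,8,8a-octahydronaphthalene-1-carbaldehyde
Conditions: Ti(OiPr)4 (10 mol %), L-(+)-diethyl tartrate (12 mol %), t-BuOOH, 4 Å MS, CH2Cl2, −20 °C
Reagents that add atoms: tert-butyl hydroperoxide CC(C)(C)OO
Why: Sharpless asymmetric epoxidation acts only on the allylic alcohol (the ring alkene is not directed) and, with L-(+)-tartrate on a geraniol-type (E)-allylic alcohol, should give the (13S,14S)-epoxide by reagent control.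

**Step 11**
Reactants: 17 (1S,5S,6R,8aS)-5-{2-[(2S,3S)-3-(hydroxymethyl)-2-methyloxiran-2-yl]ethyl}-1,5,6-trimethyl-1,2,3,5,6,7,8,8a-octahydronaphthalene-1-carbaldehyde
Product: 18 (1S,5S,6R,8aS)-1,5,6-trimethyl-5-[(3R,4S)-3,4,5-trihydroxy-3-methylpentyl]-1,2,3,5,6,7,8,8a-octahydronaphthalene-1-carbaldehyde
Conditions: HClO4 (cat.), THF/H2O, 0 °C → rt
Reagents that add atoms: water O
Why: Acid-catalysed hydration should open the 2,3-epoxy alcohol at the tertiary C13 (C14 is deactivated by the adjacent CH2OH) with inversion, turning (13S,14S) into the (13R,14S) triol, i.e. net anti-dihydroxylation of the E-alkene.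

**Step 12**
Reactants: 18 (1S,5S,6R,8aS)-1,5,6-trimethyl-5-[(3R,4S)-3,4,5-trihydroxy-3-methylpentyl]-1,2,3,5,6,7,8,8a-octahydronaphthalene-1-carbaldehyde
Product: 19 (1S,5S,6R,8aS)-5-[(3R,4S)-4,5-bis(acetyloxy)-3-hydroxy-3-methylpentyl]-1,5,6-trimethyl-1,2,3,5,6,7,8,8a-octahydronaphthalene-1-carbaldehyde
Conditions: Ac2O, pyridine, DMAP (cat.), CH2Cl2, 0 °C
Reagents that add atoms: acetic anhydride CC(=O)OC(C)=O
Why: DMAP-catalysed acetylation should acylate the primary and secondary hydroxyls while the tertiary C13–OH is too hindered to react at 0 °C.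

**Step 13**
Reactants: 19 (1S,5S,6R,8aS)-5-[(3R,4S)-4,5-bis(acetyloxy)-3-hydroxy-3-methylpentyl]-1,5,6-trimethyl-1,2,3,5,6,7,8,8a-octahydronaphthalene-1-carbaldehyde
Product: 20 (1S,5S,6R,8aS)-5-[(3R,4S)-4,5-bis(acetyloxy)-3-hydroxy-3-methylpentyl]-1,5,6-trimethyl-1,2,3,5,6,7,8,8a-octahydronaphthalene-1-carboxylic acid (target)
Conditions: NaClO2, NaH2PO4, 2-methyl-2-butene, t-BuOH/H2O, rt
Reagents that add atoms: sodium chlorite [Na+].[O-]Cl=O
Why: Pinnick oxidation converts the hindered aldehyde into the acid under buffered conditions that should leave the acetates, the tertiary alcohol and (with the alkene scavenger) the ring double bond untouched.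

**Compound list**
1 | 2-methylcyclohex-2-en-1-one | CC1=CCCCC1=O | starting material
2 | dimethyl{[(3R)-2,3-dimethylcyclohex-1-en-1-yl]oxy}alumane | C[C@@H]1CCCC(O[Al](C)C)=C1C | intermediate
3 | (2R,3R)-2-(1-hydroxyethyl)-2,3-dimethylcyclohexan-1-one (carbinol epimers; C2 descriptor differs from 4 only through CIP priorities) | CC(O)[C@]1(C)C(=O)CCC[C@H]1C | intermediate
4 | (2S,3R)-2-ethenyl-2,3-dimethylcyclohexan-1-one | C=C[C@]1(C)C(=O)CCC[C@H]1C | intermediate
5 | but-2-yn-1-ol | CC#CCO | starting material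
6 | tert-butyl(but-2-yn-1-yloxy)dimethylsilane | CC#CCO[Si](C)(C)C(C)(C)C | intermediate
7 | chlorobis(cyclopentadienyl){(2E)-4-[(tert-butyldimethylsilyl)oxy]but-2-en-2-yl}zirconium | C/C(=C\CO[Si](C)(C)C(C)(C)C)[Zr](Cl)(C1C=CC=C1)C1C=CC=C1 | intermediate
8 | tert-butyl{[(2E)-3-iodobut-2-en-1-yl]oxy}dimethylsilane | C/C(I)=C\CO[Si](C)(C)C(C)(C)C | intermediate
9 | 9-{2-[(1S,2R)-1,2-dimethyl-6-oxocyclohexyl]ethyl}-9-borabicyclo[3.3.1]nonane | C1CCC2CCCC1B2CC[C@]1(C)C(=O)CCC[C@H]1C | intermediate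
10 | (2S,3R)-2-[(3E)-5-{[tert-butyl(dimethyl)silyl]oxy}-3-methylpent-3-en-1-yl]-2,3-dimethylcyclohexan-1-one | CC(C)(C)[Si](C)(C)OC/C=C(C)/CC[C@]1(C)C(=O)CCC[C@H]1C | intermediate
11 | potassium (5R,6S)-6-[(3E)-5-{[tert-butyl(dimethyl)silyl]oxy}-3-methylpent-3-en-1-yl]-5,6-dimethylcyclohex-1-en-1-olate | CC(C)(C)[Si](C)(C)OC/C=C(C)/CC[C@]1(C)C([O-])=CCC[C@H]1C.[K+] | intermediate
12 | (5R,6S)-6-[(3E)-5-{[tert-butyl(dimethyl)silyl]oxy}-3-methylpent-3-en-1-yl]-5,6-dimethylcyclohex-1-en-1-yl trifluoromethanesulfonate | CC(C)(C)[Si](C)(C)OC/C=C(C)/CC[C@]1(C)C(OS(=O)(=O)C(F)(F)F)=CCC[C@H]1C | intermediate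
13 | tert-butyl({(2E)-5-[(1S,6R)-2-ethenyl-1,6-dimethylcyclohex-2-en-1-yl]-3-methylpent-2-en-1-yl}oxy)dimethylsilane | CC(C)(C)[Si](C)(C)OC/C=C(C)/CC[C@]1(C)C(C=C)=CCC[C@H]1C | intermediate
14 | methacrolein (2-methylprop-2-enal) | CC(=C)C=O | starting material
15 | (1S,5S,6R,8aS)-5-[(3E)-5-{[tert-butyl(dimethyl)silyl]oxy}-3-methylpent-3-en-1-yl]-1,5,6-trimethyl-1,2,3,5,6,7,8,8a-octahydronaphthalene-1-carbaldehyde | CC(C)(C)[Si](C)(C)OC/C=C(C)/CC[C@]1(C)C2=CCC[C@](C)(C=O)[C@H]2CC[C@H]1C | intermediate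
16 | (1S,5S,6R,8aS)-5-[(3E)-5-hydroxy-3-methylpent-3-en-1-yl]-1,5,6-trimethyl-1,2,3,5,6,7,8,8a-octahydronaphthalene-1-carbaldehyde | OC/C=C(C)/CC[C@]1(C)C2=CCC[C@](C)(C=O)[C@H]2CC[C@H]1C | intermediate
17 | (1S,5S,6R,8aS)-5-{2-[(2S,3S)-3-(hydroxymethyl)-2-methyloxiran-2-yl]ethyl}-1,5,6-trimethyl-1,2,3,5,6,7,8,8a-octahydronaphthalene-1-carbaldehyde | OC[C@@H]1O[C@@]1(C)CC[C@]1(C)C2=CCC[C@](C)(C=O)[C@H]2CC[C@H]1C | intermediate
18 | (1S,5S,6R,8aS)-1,5,6-trimethyl-5-[(3R,4S)-3,4,5-trihydroxy-3-methylpentyl]-1,2,3,5,6,7,8,8a-octahydronaphthalene-1-carbaldehyde | OC[C@H](O)[C@](C)(O)CC[C@]1(C)C2=CCC[C@](C)(C=O)[C@H]2CC[C@H]1C | intermediate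
19 | (1S,5S,6R,8aS)-5-[(3R,4S)-4,5-bis(acetyloxy)-3-hydroxy-3-methylpentyl]-1,5,6-trimethyl-1,2,3,5,6,7,8,8a-octahydronaphthalene-1-carbaldehyde | CC(=O)OC[C@H](OC(C)=O)[C@](C)(O)CC[C@]1(C)C2=CCC[C@](C)(C=O)[C@H]2CC[C@H]1C | intermediate
20 | (1S,5S,6R,8aS)-5-[(3R,4S)-4,5-bis(acetyloxy)-3-hydroxy-3-methylpentyl]-1,5,6-trimethyl-1,2,3,5,6,7,8,8a-octahydronaphthalene-1-carboxylic acid | CC(=O)OC[C@H](OC(C)=O)[C@](C)(O)CC[C@]1(C)C2=CCC[C@](C)(C(=O)O)[C@H]2CC[C@H]1C | target

**Step count:** 13 steps in total. Longest linear sequence: 11 steps (1, 2, 5–13); steps 3 and 4 are the branch to 8.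

**Steps most likely to fail**

Step 8. The catalyst may fail to override the diene's own preference for attack anti to a pseudoaxial C9 methyl, or an endo mode may leak through; either gives C5 or C4 epimers. The fallback sets out from 3 and comes back at 15, and it moves the cycloaddition ahead of the chain extension so that the substrate shields the wrong face. Aldol 3 would be silylated (Et3SiOTf, 2,6-lutidine) to the triethylsilyl ether F1, converted (KHMDS, PhNTf2) into the enol triflate F2 and vinylated (Stille) to the diene F3. In F3 the α-branched silyloxyethyl group on C9 should sit pseudoaxial (allylic strain) and block the face that must stay free, so the same catalysed Diels–Alder reaction with 14 should be matched and give the aldehyde F4. Desilylation (HF·pyridine) to the alcohol F5, Burgess dehydration to the vinyl aldehyde F6, hydroboration with excess 9-BBN (which also reduces the aldehyde) and Suzuki coupling with 8 to the primary alcohol F7, and Dess–Martin oxidation would return to 15.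

Step 1. Trapping of the hindered aluminium enolate by acetaldehyde may be incomplete or reversible (retro-aldol), or the trans selectivity at the new quaternary carbon may erode. The fallback sets out from 1 and comes back at 10, replacing the aldol/dehydration/hydroboration sequence by an irreversible C-allylation. The same conjugate addition to 1 via 2 would be followed by MeLi and allyl iodide to give the allyl ketone F8. Ozonolysis (PPh3 work-up) would give the keto aldehyde F9, which is reduced chemoselectively (NaBH(OAc)3) to the hydroxy ketone F10. Appel iodination (I2, PPh3, imidazole) gives the iodide F11, zinc insertion (Zn, LiCl, THF) the alkylzinc iodide F12, and Negishi coupling with 8 (Pd(dppf)Cl2) gives 10.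

Step 11. Ionisation at the tertiary C13 may give partial retention, or water may attack C14 instead; both give side-chain diastereomers that would be hard to separate. The fallback sets out from 17 and comes back at 18, delivering the nucleophile inside a titanium chelate instead of by free acid catalysis. Ti(OiPr)4-mediated opening of 17 with benzoic acid (C3-selective opening of a 2,3-epoxy alcohol, with inversion) would give the tertiary benzoate F13, and methanolysis (K2CO3, MeOH) would give 18.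

**Further compounds**
F1 | step 8 | (2R,3R)-2,3-dimethyl-2-{1-[(triethylsilyl)oxy]ethyl}cyclohexan-1-one | CC(O[Si](CC)(CC)CC)[C@]1(C)C(=O)CCC[C@H]1C
F2 | step 8 | (5R,6R)-5,6-dimethyl-6-{1-[(triethylsilyl)oxy]ethyl}cyclohex-1-en-1-yl trifluoromethanesulfonate | CC(O[Si](CC)(CC)CC)[C@]1(C)C(OS(=O)(=O)C(F)(F)F)=CCC[C@H]1C
F3 | step 8 | ({1-[(1S,6R)-2-ethenyl-1,6-dimethylcyclohex-2-en-1-yl]ethyl}oxy)triethylsilane | CC(O[Si](CC)(CC)CC)[C@]1(C)C(C=C)=CCC[C@H]1C
F4 | step 8 | (1S,5S,6R,8aS)-1,5,6-trimethyl-5-{1-[(triethylsilyl)oxy]ethyl}-1,2,3,5,6,7,8,8a-octahydronaphthalene-1-carbaldehyde | CC(O[Si](CC)(CC)CC)[C@]1(C)C2=CCC[C@](C)(C=O)[C@H]2CC[C@H]1C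
F5 | step 8 | (1S,5S,6R,8aS)-5-(1-hydroxyethyl)-1,5,6-trimethyl-1,2,3,5,6,7,8,8a-octahydronaphthalene-1-carbaldehyde | CC(O)[C@]1(C)C2=CCC[C@](C)(C=O)[C@H]2CC[C@H]1C
F6 | step 8 | (1S,5S,6R,8aS)-5-ethenyl-1,5,6-trimethyl-1,2,3,5,6,7,8,8a-octahydronaphthalene-1-carbaldehyde | C=C[C@]1(C)C2=CCC[C@](C)(C=O)[C@H]2CC[C@H]1C
F7 | step 8 | {(1S,5S,6R,8aS)-5-[(3E)-5-{[tert-butyl(dimethyl)silyl]oxy}-3-methylpent-3-en-1-yl]-1,5,6-trimethyl-1,2,3,5,6,7,8,8a-octahydronaphthalen-1-yl}methanol | CC(C)(C)[Si](C)(C)OC/C=C(C)/CC[C@]1(C)C2=CCC[C@](C)(CO)[C@H]2CC[C@H]1C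
F8 | step 1 | (2S,3R)-2,3-dimethyl-2-(prop-2-en-1-yl)cyclohexan-1-one | C=CC[C@]1(C)C(=O)CCC[C@H]1C
F9 | step 1 | [(1S,2R)-1,2-dimethyl-6-oxocyclohexyl]acetaldehyde | O=CC[C@]1(C)C(=O)CCC[C@H]1C
F10 | step 1 | (2S,3R)-2-(2-hydroxyethyl)-2,3-dimethylcyclohexan-1-one | OCC[C@]1(C)C(=O)CCC[C@H]1C
F11 | step 1 | (2S,3R)-2-(2-iodoethyl)-2,3-dimethylcyclohexan-1-one | ICC[C@]1(C)C(=O)CCC[C@H]1C
F12 | step 1 | {2-[(1S,2R)-1,2-dimethyl-6-oxocyclohexyl]ethyl}(iodo)zinc | I[Zn]CC[C@]1(C)C(=O)CCC[C@H]1C
F13 | step 11 | (1S,5S,6R,8aS)-5-[(3R,4S)-3-(benzoyloxy)-4,5-dihydroxy-3-methylpentyl]-1,5,6-trimethyl-1,2,3,5,6,7,8,8a-octahydronaphthalene-1-carbaldehyde | OC[C@H](O)[C@](C)(OC(=O)c1ccccc1)CC[C@]1(C)C2=CCC[C@](C)(C=O)[C@H]2CC[C@H]1C
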